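## Retrosynthetic overview

1. Both esters are cleaved last (C3 tiglate, then C9 senecioate), leaving a 3-O-silyl 9α-hydroxy-8-ketone; the 9α-OH and the trans ring fusion come from the C9=C10 enone by dissolving-metal reduction, enolate silylation and Rubottom oxidation.
2. The isopropenyl group is masked as CH(CH3)CH2SePh and released by selenoxide elimination, so C7 can be equilibrated under base without the double bond moving into conjugation.
3. Ring B is opened Robinson-style: the C9–C10 bond by an intramolecular aldol condensation (the ring closure) and the C5–C6 bond by a Michael addition, giving ring-A enol silane (fragment A) and an α-methylene methyl ketone (fragment B).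
4. Fragment A comes from 4-hydroxycyclohexanone (desymmetrising deprotonation, Saegusa oxidation, α-methylation, anti conjugate methylation); fragment B comes from isoprenol (bromide, selenide, aldehyde, α-methylenation, methyl ketone).
5. Ring order: ring A is present from the start; ring B is formed second, in the aldol closure.

Assumptions: positions use eremophilane numbering (C3 tiglate carbon, C4/C5 methyl carbons, C7 isopropenyl carbon, C8 ketone, C9 senecioate carbon, C10 ring-fusion CH; β is the face of the two methyls). The (S,S)-lithium amide of step 2 is taken to give the (4R)-enol silane by analogy with 4-tert-butylcyclohexanone; if the sense is opposite, the (R,R)-amide is used.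

## Route

Step 1
Reactants: 1 4-hydroxycyclohexan-1-one
Product: 2 4-[(tert-butyldimethylsilyl)oxy]cyclohexan-1-one
Conditions: TBSCl, imidazole, DMF, 0 °C → rt
Reagents that add atoms: tert-butyldimethylsilyl chloride (TBSCl), CC(C)(C)[Si](C)(C)Cl
Why: Standard silylation of the secondary alcohol; the TBS ether survives the later organometallic, basic and dissolving-metal steps.

Step 2
Reactants: 2 4-[(tert-butyldimethylsilyl)oxy]cyclohexan-1-one
Product: 3 {[(4R)-4-[(tert-butyldimethylsilyl)oxy]cyclohex-1-en-1-yl]oxy}trimethylsilane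
Conditions: LiN[(S)-CH(CH3)Ph]2 (from the amine and n-BuLi), TMSCl (internal quench), THF, −100 °C
Reagents that add atoms: chlorotrimethylsilane (TMSCl), C[Si](C)(C)Cl
Why: Enantioselective deprotonation of the prochiral ketone by the chiral lithium amide (desymmetrisation) with in situ silylation fixes the absolute configuration of the carbinol carbon (later C3), typically about 90% ee.

Step 3
Reactants: 3 {[(4R)-4-[(tert-butyldimethylsilyl)oxy]cyclohex-1-en-1-yl]oxy}trimethylsilane
Product: 4 (4R)-4-[(tert-butyldimethylsilyl)oxy]cyclohex-2-en-1-one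
Conditions: Pd(OAc)2 (10 mol%), O2 (1 atm), DMSO, rt
Reagents that add atoms: none
Why: Saegusa–Ito oxidation introduces the double bond only on the enol-ether side, so the stereocentre is retained.

Step 4
Reactants: 4 (4R)-4-[(tert-butyldimethylsilyl)oxy]cyclohex-2-en-1-one
Product: 5 (4R)-4-[(tert-butyldimethylsilyl)oxy]-2-iodocyclohex-2-en-1-one
Conditions: I2, pyridine/CH2Cl2 (1:1), 0 °C → rt
Reagents that add atoms: iodine, II
Why: Johnson α-iodination of the enone (pyridine addition, iodination of the enolate, elimination) under conditions too mild to touch the γ-stereocentre.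

Step 5
Reactants: 5 (4R)-4-[(tert-butyldimethylsilyl)oxy]-2-iodocyclohex-2-en-1-one
Product: 6 (4R)-4-[(tert-butyldimethylsilyl)oxy]-2-methylcyclohex-2-en-1-one
Conditions: Me4Sn, PdCl2(PhCN)2 (5 mol%), AsPh3, CuI, NMP, 80 °C
Reagents that add atoms: tetramethylstannane, C[Sn](C)(C)C
Why: Stille coupling of the α-iodoenone installs the methyl group that becomes the angular C5 methyl.

Step 6
Reactants: 6 (4R)-4-[(tert-butyldimethylsilyl)oxy]-2-methylcyclohex-2-en-1-one
Product: 7 {[(3R,4R)-4-[(tert-butyldimethylsilyl)oxy]-2,3-dimethylcyclohex-1-en-1-yl]oxy}trimethylsilane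
Conditions: MeMgBr, CuBr·SMe2 (10 mol%), TMSCl, DMPU, THF, −78 °C; Et3N, cold aq. NaHCO3
Reagents that add atoms: methylmagnesium bromide, C[Mg]Br; chlorotrimethylsilane, C[Si](C)(C)Cl
Why: Copper-catalysed conjugate addition delivers methyl anti to the neighbouring silyloxy group (C4 methyl trans to the C3 oxygen), and TMSCl traps the enolate regiospecifically as the tetrasubstituted enol silane.

Step 7
Reactants: 8 3-methylbut-3-en-1-ol
Product: 9 4-bromo-3-methylbutan-1-ol
Conditions: HBr (g), (PhCO2)2 (2 mol%), hν, pentane, −20 °C; used at once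
Reagents that add atoms: hydrogen bromide, Br
Why: Peroxide-initiated radical chain (Kharasch) addition puts bromine on the terminal carbon via the tertiary radical; the new stereocentre is racemic and is destroyed in step 14.

Step 8
Reactants: 9 4-bromo-3-methylbutan-1-ol
Product: 10 3-methyl-4-(phenylselanyl)butan-1-ol
Conditions: (PhSe)2, NaBH4, EtOH, 0 °C; then 9, 0 °C → rt
Reagents that add atoms: diphenyl diselenide, c1ccc(cc1)[Se][Se]c1ccccc1
Why: SN2 displacement of the primary bromide by the soft, weakly basic selenolate outruns cyclisation to the tetrahydrofuran.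

Step 9
Reactants: 10 3-methyl-4-(phenylselanyl)butan-1-ol
Product: 11 3-methyl-4-(phenylselanyl)butanal
Conditions: Dess–Martin periodinane, NaHCO3, CH2Cl2, 0 °C → rt
Reagents that add atoms: none
Why: Buffered Dess–Martin oxidation of the primary alcohol leaves the selenide untouched.

Step 10
Reactants: 11 3-methyl-4-(phenylselanyl)butanal
Product: 12 3-methyl-2-methylidene-4-(phenylselanyl)butanal
Conditions: aq. CH2O (37%), pyrrolidine (10 mol%), EtCO2H (10 mol%), iPrOH, 45 °C
Reagents that add atoms: formaldehyde, C=O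
Why: Amine/acid-catalysed Mannich condensation followed by elimination (α-methylenation of an aldehyde) gives the 2-substituted acrolein.

Step 11
Reactants: 12 3-methyl-2-methylidene-4-(phenylselanyl)butanal
Product: 13 4-methyl-3-methylidene-5-(phenylselanyl)pentan-2-ol
Conditions: MeMgBr, THF, −78 °C; aq. NH4Cl
Reagents that add atoms: methylmagnesium bromide, C[Mg]Br
Why: Grignard 1,2-addition to the enal; the new carbinol centre is oxidised in the next step.

Step 12
Reactants: 13 4-methyl-3-methylidene-5-(phenylselanyl)pentan-2-ol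
Product: 14 4-methyl-3-methylidene-5-(phenylselanyl)pentan-2-one
Conditions: Dess–Martin periodinane, NaHCO3, CH2Cl2, 0 °C; used freshly
Reagents that add atoms: none
Why: Dess–Martin oxidation of the allylic alcohol gives the α-substituted vinyl ketone, the Michael acceptor carrying the masked isopropenyl group.

Step 13
Reactants: 7 {[(3R,4R)-4-[(tert-butyldimethylsilyl)oxy]-2,3-dimethylcyclohex-1-en-1-yl]oxy}trimethylsilane; 14 4-methyl-3-methylidene-5-(phenylselanyl)pentan-2-one
Product: 18 (3S,4aR,5R,6R)-6-[(tert-butyldimethylsilyl)oxy]-4a,5-dimethyl-3-[1-(phenylselanyl)propan-2-yl]-4,4a,5,6,7,8-hexahydronaphthalen-2(3H)-one, via lithium enolate 15 (not isolated), via diketone 16 (not isolated), via ketol 17 (not isolated)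
Conditions: MeLi (1.0 equiv), THF, 0 °C → rt; 14, −78 → −20 °C; NaOMe (0.5 equiv), MeOH, 0 → 50 °C
Reagents that add atoms: none
Why: Robinson annulation: the regiodefined enolate undergoes Michael addition anti to the adjacent C4 methyl (new C5 quaternary centre, methyls cis), ring B then closes by intramolecular aldol condensation of C9 onto C10, and methoxide equilibrates the saturated C7 side chain to the equatorial 7α position.

Step 14
Reactants: 18 (3S,4aR,5R,6R)-6-[(tert-butyldimethylsilyl)oxy]-4a,5-dimethyl-3-[1-(phenylselanyl)propan-2-yl]-4,4a,5,6,7,8-hexahydronaphthalen-2(3H)-one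
Product: 20 (3S,4aR,5R,6R)-6-[(tert-butyldimethylsilyl)oxy]-4a,5-dimethyl-3-(prop-1-en-2-yl)-4,4a,5,6,7,8-hexahydronaphthalen-2(3H)-one, via selenoxide 19 (not isolated)
Conditions: mCPBA (1.05 equiv), CH2Cl2, −78 °C; iPr2NH, −78 °C → rt
Reagents that add atoms: none
Why: Selenium is oxidised chemoselectively and the selenoxide undergoes syn-elimination through its only β-hydrogen (the side-chain CH), unveiling the isopropenyl group without touching C7.

Step 15
Reactants: 20 (3S,4aR,5R,6R)-6-[(tert-butyldimethylsilyl)oxy]-4a,5-dimethyl-3-(prop-1-en-2-yl)-4,4a,5,6,7,8-hexahydronaphthalen-2(3H)-one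
Product: 24 (1S,3S,4aR,5R,6R,8aR)-6-[(tert-butyldimethylsilyl)oxy]-1-hydroxy-4a,5-dimethyl-3-(prop-1-en-2-yl)octahydronaphthalen-2(1H)-one, via lithium enolate 21 (not isolated), via silyl enol ether 22 (not isolated), via silyloxy ketone 23 (not isolated)
Conditions: Li, NH3(l)/THF, t-BuOH (1.0 equiv), −78 °C; isoprene; NH3 off; TMSCl, Et3N, THF, −78 → 0 °C; volatiles off, pentane, cannula filtration; mCPBA (1.05 equiv), NaHCO3, CH2Cl2, −20 °C; citric acid, MeOH, 0 °C
Reagents that add atoms: meta-chloroperbenzoic acid (mCPBA), O=C(OO)c1cccc(Cl)c1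
Why: Dissolving-metal reduction of the enone gives the trans ring fusion (axial protonation at C10) and the C8–C9 enolate regiospecifically; silylation and Rubottom oxidation from the α face, anti to the axial C5 methyl, give the equatorial 9α-OH, the enol silane reacting far faster with the peracid than the isopropenyl group.

Step 16
Reactants: 24 (1S,3S,4aR,5R,6R,8aR)-6-[(tert-butyldimethylsilyl)oxy]-1-hydroxy-4a,5-dimethyl-3-(prop-1-en-2-yl)octahydronaphthalen-2(1H)-one; 25 3-methylbut-2-enoyl chloride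
Product: 26 (1S,3S,4aR,5R,6R,8aR)-6-[(tert-butyldimethylsilyl)oxy]-4a,5-dimethyl-2-oxo-3-(prop-1-en-2-yl)decahydronaphthalen-1-yl 3-methylbut-2-enoate
Conditions: pyridine, DMAP (10 mol%), CH2Cl2, 0 °C → rt
Reagents that add atoms: none
Why: DMAP-catalysed acylation of the α-ketol in pyridine (no trialkylamine, to avoid deconjugating the senecioyl group through a vinylketene) proceeds with retention at C9.

Step 17
Reactants: 26 (1S,3S,4aR,5R,6R,8aR)-6-[(tert-butyldimethylsilyl)oxy]-4a,5-dimethyl-2-oxo-3-(prop-1-en-2-yl)decahydronaphthalen-1-yl 3-methylbut-2-enoate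
Product: 27 (1S,3S,4aR,5R,6R,8aR)-6-hydroxy-4a,5-dimethyl-2-oxo-3-(prop-1-en-2-yl)decahydronaphthalen-1-yl 3-methylbut-2-enoate
Conditions: HF·pyridine, pyridine/THF, 0 °C → rt
Reagents that add atoms: none
Why: Fluoride-mediated desilylation under buffered, mildly acidic conditions leaves the α-acyloxy ketone and the isopropenyl group intact.

Step 18
Reactants: 27 (1S,3S,4aR,5R,6R,8aR)-6-hydroxy-4a,5-dimethyl-2-oxo-3-(prop-1-en-2-yl)decahydronaphthalen-1-yl 3-methylbut-2-enoate; 28 (2E)-2-methylbut-2-enoyl chloride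
Product: 29 (1R,2R,4aR,5S,7S,8aR)-1,8a-dimethyl-5-[(3-methylbut-2-enoyl)oxy]-6-oxo-7-(prop-1-en-2-yl)decahydronaphthalen-2-yl (2E)-2-methylbut-2-enoate
Conditions: DMAP, pyridine, CH2Cl2, rt → 40 °C
Reagents that add atoms: none
Why: DMAP-catalysed acylation of the equatorial C3 alcohol with the (E)-acid chloride gives the tiglate with retention at C3; the mild base does not disturb the equatorial C7 and C9 centres.

## Compound list

1 | 4-hydroxycyclohexan-1-one | O=C1CCC(O)CC1 | starting material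
2 | 4-[(tert-butyldimethylsilyl)oxy]cyclohexan-1-one | CC(C)(C)[Si](C)(C)OC1CCC(=O)CC1 | intermediate
3 | {[(4R)-4-[(tert-butyldimethylsilyl)oxy]cyclohex-1-en-1-yl]oxy}trimethylsilane | C[Si](C)(C)OC1=CC[C@H](O[Si](C)(C)C(C)(C)C)CC1 | intermediate
4 | (4R)-4-[(tert-butyldimethylsilyl)oxy]cyclohex-2-en-1-one | O=C1C=C[C@H](O[Si](C)(C)C(C)(C)C)CC1 | intermediate
5 | (4R)-4-[(tert-butyldimethylsilyl)oxy]-2-iodocyclohex-2-en-1-one | O=C1C(I)=C[C@H](O[Si](C)(C)C(C)(C)C)CC1 | intermediate
6 | (4R)-4-[(tert-butyldimethylsilyl)oxy]-2-methylcyclohex-2-en-1-one | O=C1C(C)=C[C@H](O[Si](C)(C)C(C)(C)C)CC1 | intermediate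
7 | {[(3R,4R)-4-[(tert-butyldimethylsilyl)oxy]-2,3-dimethylcyclohex-1-en-1-yl]oxy}trimethylsilane (fragment A) | C[Si](C)(C)OC1=C(C)[C@@H](C)[C@H](O[Si](C)(C)C(C)(C)C)CC1 | intermediate
8 | 3-methylbut-3-en-1-ol (isoprenol) | C=C(C)CCO | starting material
9 | 4-bromo-3-methylbutan-1-ol (racemic) | OCCC(C)CBr | intermediate
10 | 3-methyl-4-(phenylselanyl)butan-1-ol (racemic) | OCCC(C)C[Se]c1ccccc1 | intermediate
11 | 3-methyl-4-(phenylselanyl)butanal (racemic) | O=CCC(C)C[Se]c1ccccc1 | intermediate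
12 | 3-methyl-2-methylidene-4-(phenylselanyl)butanal (racemic) | O=CC(=C)C(C)C[Se]c1ccccc1 | intermediate
13 | 4-methyl-3-methylidene-5-(phenylselanyl)pentan-2-ol (diastereomer mixture) | CC(O)C(=C)C(C)C[Se]c1ccccc1 | intermediate
14 | 4-methyl-3-methylidene-5-(phenylselanyl)pentan-2-one (racemic; fragment B) | CC(=O)C(=C)C(C)C[Se]c1ccccc1 | intermediate
15 | lithium (3R,4R)-4-[(tert-butyldimethylsilyl)oxy]-2,3-dimethylcyclohex-1-en-1-olate (lithium enolate, forms in the flask in step 13) | [Li+].[O-]C1=C(C)[C@@H](C)[C@H](O[Si](C)(C)C(C)(C)C)CC1 | intermediate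
16 | (2R,3R,4R)-4-[(tert-butyldimethylsilyl)oxy]-2,3-dimethyl-2-{3-oxo-2-[1-(phenylselanyl)propan-2-yl]butyl}cyclohexan-1-one (diketone, side-chain centres unfixed, forms in the flask in step 13) | CC(=O)C(C[C@]1(C)[C@@H](C)[C@H](O[Si](C)(C)C(C)(C)C)CCC1=O)C(C)C[Se]c1ccccc1 | intermediate
17 | (4aR,5R,6R)-6-[(tert-butyldimethylsilyl)oxy]-8a-hydroxy-4a,5-dimethyl-3-[1-(phenylselanyl)propan-2-yl]octahydronaphthalen-2(1H)-one (aldol ketol, C3, C8a and side-chain centres unfixed, forms in the flask in step 13) | c3ccccc3[Se]CC(C)C1C[C@]2(C)[C@@H](C)[C@H](O[Si](C)(C)C(C)(C)C)CCC2(O)CC1=O | intermediate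
18 | (3S,4aR,5R,6R)-6-[(tert-butyldimethylsilyl)oxy]-4a,5-dimethyl-3-[1-(phenylselanyl)propan-2-yl]-4,4a,5,6,7,8-hexahydronaphthalen-2(3H)-one (both epimers at the side-chain CH) | c3ccccc3[Se]CC(C)[C@@H]1C[C@]2(C)[C@@H](C)[C@H](O[Si](C)(C)C(C)(C)C)CCC2=CC1=O | intermediate
19 | (3S,4aR,5R,6R)-6-[(tert-butyldimethylsilyl)oxy]-4a,5-dimethyl-3-[1-(phenylseleninyl)propan-2-yl]-4,4a,5,6,7,8-hexahydronaphthalen-2(3H)-one (selenoxide, forms in the flask in step 14) | O=[Se](CC(C)[C@@H]1C[C@]2(C)[C@@H](C)[C@H](O[Si](C)(C)C(C)(C)C)CCC2=CC1=O)c1ccccc1 | intermediate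
20 | (3S,4aR,5R,6R)-6-[(tert-butyldimethylsilyl)oxy]-4a,5-dimethyl-3-(prop-1-en-2-yl)-4,4a,5,6,7,8-hexahydronaphthalen-2(3H)-one (O-TBS petasol) | C=C(C)[C@@H]1C[C@]2(C)[C@@H](C)[C@H](O[Si](C)(C)C(C)(C)C)CCC2=CC1=O | intermediate
21 | lithium (3S,4aS,5R,6R,8aS)-6-[(tert-butyldimethylsilyl)oxy]-4a,5-dimethyl-3-(prop-1-en-2-yl)-3,4,4a,5,6,7,8,8a-octahydronaphthalen-2-olate (C8–C9 enolate of the trans-fused ketone, forms in the flask in step 15) | C=C(C)[C@@H]1C[C@]2(C)[C@@H](C)[C@H](O[Si](C)(C)C(C)(C)C)CC[C@H]2C=C1[O-].[Li+] | intermediate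
22 | (3S,4aS,5R,6R,8aS)-6-[(tert-butyldimethylsilyl)oxy]-4a,5-dimethyl-3-(prop-1-en-2-yl)-2-[(trimethylsilyl)oxy]-3,4,4a,5,6,7,8,8a-octahydronaphthalene (silyl enol ether, forms in the flask in step 15) | C=C(C)[C@@H]1C[C@]2(C)[C@@H](C)[C@H](O[Si](C)(C)C(C)(C)C)CC[C@H]2C=C1O[Si](C)(C)C | intermediate
23 | (1S,3S,4aR,5R,6R,8aR)-6-[(tert-butyldimethylsilyl)oxy]-4a,5-dimethyl-3-(prop-1-en-2-yl)-1-[(trimethylsilyl)oxy]octahydronaphthalen-2(1H)-one (silyloxy ketone, forms in the flask in step 15) | C=C(C)[C@@H]1C[C@]2(C)[C@@H](C)[C@H](O[Si](C)(C)C(C)(C)C)CC[C@H]2[C@H](O[Si](C)(C)C)C1=O | intermediate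
24 | (1S,3S,4aR,5R,6R,8aR)-6-[(tert-butyldimethylsilyl)oxy]-1-hydroxy-4a,5-dimethyl-3-(prop-1-en-2-yl)octahydronaphthalen-2(1H)-one | C=C(C)[C@@H]1C[C@]2(C)[C@@H](C)[C@H](O[Si](C)(C)C(C)(C)C)CC[C@H]2[C@H](O)C1=O | intermediate
25 | 3-methylbut-2-enoyl chloride (senecioyl chloride) | CC(C)=CC(=O)Cl | starting material
26 | (1S,3S,4aR,5R,6R,8aR)-6-[(tert-butyldimethylsilyl)oxy]-4a,5-dimethyl-2-oxo-3-(prop-1-en-2-yl)decahydronaphthalen-1-yl 3-methylbut-2-enoate | C=C(C)[C@@H]1C[C@]2(C)[C@@H](C)[C@H](O[Si](C)(C)C(C)(C)C)CC[C@H]2[C@H](OC(=O)C=C(C)C)C1=O | intermediate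
27 | (1S,3S,4aR,5R,6R,8aR)-6-hydroxy-4a,5-dimethyl-2-oxo-3-(prop-1-en-2-yl)decahydronaphthalen-1-yl 3-methylbut-2-enoate | C=C(C)[C@@H]1C[C@]2(C)[C@@H](C)[C@H](O)CC[C@H]2[C@H](OC(=O)C=C(C)C)C1=O | intermediate
28 | (2E)-2-methylbut-2-enoyl chloride (tigloyl chloride) | C/C=C(\C)C(=O)Cl | starting material
29 | (1R,2R,4aR,5S,7S,8aR)-1,8a-dimethyl-5-[(3-methylbut-2-enoyl)oxy]-6-oxo-7-(prop-1-en-2-yl)decahydronaphthalen-2-yl (2E)-2-methylbut-2-enoate | C=C(C)[C@@H]1C[C@]2(C)[C@@H](C)[C@H](OC(=O)/C(C)=C/C)CC[C@H]2[C@H](OC(=O)C=C(C)C)C1=O | target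

## Step count and risks

Total step count: 18. Longest linear sequence: 12 steps (steps 1–6 then 13–18; the other branch, steps 7–12 then 13–18, is equally long).

The three steps most likely to fail:

Step 13. The hindered tetrasubstituted lithium enolate may add 1,2, polymerise 14, or give a poorer C5 diastereomer ratio because the C3 silyloxy group sits on the attacking face. The fallback sets out from enol silane 7 and adds it to 14 under Lewis-acid catalysis (Mukaiyama–Michael, TMSOTf 10 mol%, CH2Cl2, −78 °C). The adduct is collected as the trimethylsilyl enol ether of the Michael adduct F1, which is hydrolysed with citric acid in MeOH/THF to diketone 16, now isolated and purified. The route is rejoined at 16, which is cyclised separately with NaOMe in MeOH to 18.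

Step 14. The primary alkyl phenyl selenoxide may eliminate slowly, and the amine may move the new double bond into conjugation with the ketone. The fallback sets out from 18 and first reduces the ketone (NaBH4, CeCl3·7H2O, MeOH, 0 °C) to the allylic alcohol F2, so the C7 hydrogen is no longer acidic. Oxidation at selenium (NaIO4, NaHCO3, MeOH/H2O/THF, rt) gives the selenoxide F3, which eliminates in the flask to the isopropenyl allylic alcohol F4. Reoxidation with MnO2 (CH2Cl2, rt) comes back to the route at 20.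

Step 15. The one-flask reduction, silylation and oxidation depends on handling a labile trimethylsilyl enol ether and on the peracid sparing the isopropenyl group. The fallback sets out from 20, traps the reductively formed enolate 21 with TESCl, and isolates the triethylsilyl enol ether F5 by chromatography on Et3N-deactivated silica. Epoxidation with dimethyldioxirane (acetone/CH2Cl2, −78 °C) gives, after silyl migration, the 9α-triethylsilyloxy ketone F6. Selective removal of the triethylsilyl group (AcOH/THF/H2O, rt) comes back to the route at 24.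

## Further compounds

F1 | step 13 | (2R,3R,4R)-4-[(tert-butyldimethylsilyl)oxy]-2,3-dimethyl-2-{2-[1-(phenylselanyl)propan-2-yl]-3-[(trimethylsilyl)oxy]but-2-en-1-yl}cyclohexan-1-one | CC(O[Si](C)(C)C)=C(C[C@]1(C)[C@@H](C)[C@H](O[Si](C)(C)C(C)(C)C)CCC1=O)C(C)C[Se]c1ccccc1
F2 | step 14 | (3S,4aR,5R,6R)-6-[(tert-butyldimethylsilyl)oxy]-4a,5-dimethyl-3-[1-(phenylselanyl)propan-2-yl]-2,3,4,4a,5,6,7,8-octahydronaphthalen-2-ol (carbinol epimers) | c3ccccc3[Se]CC(C)[C@@H]1C[C@]2(C)[C@@H](C)[C@H](O[Si](C)(C)C(C)(C)C)CCC2=CC1O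
F3 | step 14 | (3S,4aR,5R,6R)-6-[(tert-butyldimethylsilyl)oxy]-4a,5-dimethyl-3-[1-(phenylseleninyl)propan-2-yl]-2,3,4,4a,5,6,7,8-octahydronaphthalen-2-ol | O=[Se](CC(C)[C@@H]1C[C@]2(C)[C@@H](C)[C@H](O[Si](C)(C)C(C)(C)C)CCC2=CC1O)c1ccccc1
F4 | step 14 | (3S,4aR,5R,6R)-6-[(tert-butyldimethylsilyl)oxy]-4a,5-dimethyl-3-(prop-1-en-2-yl)-2,3,4,4a,5,6,7,8-octahydronaphthalen-2-ol | C=C(C)[C@@H]1C[C@]2(C)[C@@H](C)[C@H](O[Si](C)(C)C(C)(C)C)CCC2=CC1O
F5 | step 15 | (3S,4aS,5R,6R,8aS)-6-[(tert-butyldimethylsilyl)oxy]-4a,5-dimethyl-3-(prop-1-en-2-yl)-2-[(triethylsilyl)oxy]-3,4,4a,5,6,7,8,8a-octahydronaphthalene | C=C(C)[C@@H]1C[C@]2(C)[C@@H](C)[C@H](O[Si](C)(C)C(C)(C)C)CC[C@H]2C=C1O[Si](CC)(CC)CC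
F6 | step 15 | (1S,3S,4aR,5R,6R,8aR)-6-[(tert-butyldimethylsilyl)oxy]-4a,5-dimethyl-3-(prop-1-en-2-yl)-1-[(triethylsilyl)oxy]octahydronaphthalen-2(1H)-one | C=C(C)[C@@H]1C[C@]2(C)[C@@H](C)[C@H](O[Si](C)(C)C(C)(C)C)CC[C@H]2[C@H](O[Si](CC)(CC)CC)C1=O
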